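**Retrosynthetic overview** (disconnections listed from the starting-material end)

1. Side chain and C2 stereocentre: cut at C9'–C10' (B-alkyl Suzuki of oct-1-ene 1 with 7-bromohept-1-ene 2 through borane 3 to pentadec-1-ene 4) and at C3'=C4' (cross-metathesis/hydrogenation of 4 with (S)-2-(but-3-en-1-yl)oxirane 5 through alkene 6), giving (S)-2-heptadecyloxirane 7; the oxirane CH of 5 becomes C2.
2. C3–C4 bond: CO is inserted into the CH2–O bond of 7, oxirane to oxetan-2-one 8 (three- to four-membered ring expansion).
3. C4–C4a and O1–C8a bonds: the acyl C–O bond of 8 is opened onto C2 of cyclohexane-1,3-dione 9 (enol ester 10, triketone 11) and the freed C2–O closes on the ring carbonyl, oxetanone to dihydropyranone 12 (four- to six-membered ring expansion).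
4. C4–H bond: 1,2-hydride addition to the C4 carbonyl of 12, steered by C2, gives the cis alcohol 13 (target).
5. Ring order: the carbocycle is bought in 9; oxirane (bought) → oxetanone → pyran ring, the only ring closed on the final skeleton.

Assumption: 5 is bought as the single (S)-enantiomer (primed locants above count the side chain outward from the ring).

**Step 1**
Reactants: 1 oct-1-ene; 2 7-bromohept-1-ene
Product: 4 pentadec-1-ene, via B-octyl-9-BBN 3 (not isolated)
Conditions: 9-BBN (1.0 equiv), 1 (1.1 equiv), THF, 0 °C to rt; then 2, Pd(OAc)2 (4 mol %), PCy3 (8 mol %), K3PO4·H2O (1.2 equiv), THF, rt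
Reagents that add atoms: none
Why: Anti-Markovnikov hydroboration of 1 with exactly one equivalent of 9-BBN gives the primary borane 3, which couples with the primary bromide 2 in a B-alkyl Suzuki–Miyaura sp3–sp3 cross-coupling (PCy3 lets coupling outrun β-hydride elimination, and no B–H is left to touch the alkene of 2); no stereocentre is formed.

**Step 2**
Reactants: 4 pentadec-1-ene (2.5 equiv); 5 (S)-2-(but-3-en-1-yl)oxirane
Product: 7 (S)-2-heptadecyloxirane, via alkenyl epoxide 6 (not isolated)
Conditions: second-generation Grubbs catalyst RuCl2(=CHPh)(H2IMes)(PCy3) (3 mol %), 1,4-benzoquinone (10 mol %), CH2Cl2, 40 °C; then Pd/C (10 wt % palladium on carbon), H2 (1 atm), EtOAc, rt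
Reagents that add atoms: none
Why: Olefin cross-metathesis of two unhindered terminal alkenes releases ethene and, with 4 in excess and benzoquinone suppressing Ru–H chain walking, gives 6, whose disubstituted C=C is then saturated by heterogeneous hydrogenation under conditions that leave the aliphatic oxirane and its stereocentre (carried in from 5) untouched.

**Step 3**
Reactants: 7 (S)-2-heptadecyloxirane
Product: 8 (S)-4-heptadecyloxetan-2-one
Conditions: CO (60 bar), [(salph)Al(THF)2][Co(CO)4] (2 mol %; salph = N,N'-o-phenylenebis(3,5-di-tert-butylsalicylideneiminate)), DME, 50 °C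
Reagents that add atoms: carbon monoxide, [C-]#[O+]
Why: Ring-expansion carbonylation of an epoxide: the aluminium Lewis acid activates the oxirane, [Co(CO)4]− opens it at the unhindered CH2, CO inserts into the Co–C bond and the aluminium alkoxide closes onto the acylcobalt, so the three-membered ring grows to the oxetan-2-one while the C–O bond at the stereocentre is never broken (retention, S).

**Step 4**
Reactants: 8 (S)-4-heptadecyloxetan-2-one; 9 cyclohexane-1,3-dione (1.2 equiv)
Product: 12 (2S)-2-heptadecyl-7,8-dihydro-2H-chromene-4,5(3H,6H)-dione, via enol ester 10 (not isolated), via triketone 11 (not isolated)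
Conditions: DMAP (0.2 equiv), Et3N (1.2 equiv), MeCN, 40 °C; then TsOH·H2O (1.5 equiv), 4 Å MS, 40 °C
Reagents that add atoms: none
Why: Proposed new method: DMAP is expected to open the strained β-lactone at the acyl carbon (the microscopic reverse of nucleophile-catalysed aldol-lactonisation), the dionate of 9 is O-acylated to 10, DMAP then effects the familiar enol ester to 2-acyl-1,3-dione O-to-C acyl shift to triketone 11 (held as its unreactive ammonium salt so the β-hydroxyl neither eliminates nor closes under base), and acidification lets the C2 hydroxyl condense with the enolised ring carbonyl (intramolecular vinylogous esterification) so that C4a=C8a is inserted into the lactone acyl C–O bond, a four- to six-membered ring expansion in which no bond to C2 is broken (S retained); the closest known chemistry is the DCC/DMAP or cyanide-mediated C-acylation of cyclic 1,3-diones and acyl-transfer ring expansions of lactones.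

**Step 5**
Reactants: 12 (2S)-2-heptadecyl-7,8-dihydro-2H-chromene-4,5(3H,6H)-dione
Product: 13 (2S,4R)-2-heptadecyl-4-hydroxy-2,3,4,6,7,8-hexahydro-5H-chromen-5-one
Conditions: NaBH4 (1.0 equiv), CeCl3·7H2O (1.1 equiv), MeOH/CH2Cl2, −78 °C; pH 7 buffer quench, chromatography on Et3N-deactivated silica
Reagents that add atoms: none
Why: Luche 1,2-reduction: the cerium-activated C4 carbonyl, a β-alkoxy ketone expected to be the more electrophilic of the two through the inductive pull of O1 via C2–C3, takes hydride along the axial trajectory of the half-chair that holds the heptadecyl group pseudo-equatorial, which puts the new hydroxyl pseudo-equatorial and cis to the chain (4R), as in the reduction of 2-substituted 2,3-dihydro-4H-pyran-4-ones to cis-alcohols.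

**Compound list**

1 | oct-1-ene | CCCCCCC=C | starting material
2 | 7-bromohept-1-ene | C=CCCCCCBr | starting material
3 | B-octyl-9-borabicyclo[3.3.1]nonane | CCCCCCCCB1C2CCCC1CCC2 | intermediate
4 | pentadec-1-ene | CCCCCCCCCCCCCC=C | intermediate
5 | (S)-2-(but-3-en-1-yl)oxirane | C=CCC[C@H]1CO1 | starting material
6 | (S)-2-[(E)-heptadec-3-en-1-yl]oxirane (E/Z mixture, E drawn) | CCCCCCCCCCCCC/C=C/CC[C@H]1CO1 | intermediate
7 | (S)-2-heptadecyloxirane | CCCCCCCCCCCCCCCCC[C@H]1CO1 | intermediate
8 | (S)-4-heptadecyloxetan-2-one | CCCCCCCCCCCCCCCCC[C@H]1CC(=O)O1 | intermediate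
9 | cyclohexane-1,3-dione | O=C1CCCC(=O)C1 | starting material
10 | 3-oxocyclohex-1-en-1-yl (3S)-3-hydroxyicosanoate | CCCCCCCCCCCCCCCCC[C@H](O)CC(=O)OC1=CC(=O)CCC1 | intermediate
11 | 3-hydroxy-2-[(3S)-3-hydroxyicosanoyl]cyclohex-2-en-1-one | CCCCCCCCCCCCCCCCC[C@H](O)CC(=O)C1=C(O)CCCC1=O | intermediate
12 | (2S)-2-heptadecyl-7,8-dihydro-2H-chromene-4,5(3H,6H)-dione | CCCCCCCCCCCCCCCCC[C@H]1CC(=O)C2=C(CCCC2=O)O1 | intermediate
13 | (2S,4R)-2-heptadecyl-4-hydroxy-2,3,4,6,7,8-hexahydro-5H-chromen-5-one | CCCCCCCCCCCCCCCCC[C@H]1C[C@@H](O)C2=C(CCCC2=O)O1 | target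

**Totals and risks**

Total steps: 5. Longest linear sequence: 5 (1 → 4 → 7 → 8 → 12 → 13).

Steps most likely to fail:

Step 4 (the proposed new step). The dionate may instead attack the lactone at C2 by SN2 (O- or C-alkylation with inversion). The ring-opened acyl species may oligomerise to polyester. Dehydration of 11 to an enoyl dione followed by oxa-Michael closure would give 12 with eroded ee. 12 itself can lose its C2 configuration by base-induced retro-oxa-Michael, which is why the base is quenched before the ring closes. Fallback using known chemistry, setting out from 8 and coming back at 12: methanolysis of 8 (NaOMe cat., MeOH) gives methyl (3S)-3-hydroxyicosanoate F1; silylation (TBSCl, imidazole, DMF) gives methyl (3S)-3-[(tert-butyldimethylsilyl)oxy]icosanoate F2; saponification (LiOH, THF/H2O) gives (3S)-3-[(tert-butyldimethylsilyl)oxy]icosanoic acid F3; the established one-pot DCC/DMAP O-acylation and O-to-C rearrangement with 9 gives 2-{(3S)-3-[(tert-butyldimethylsilyl)oxy]icosanoyl}-3-hydroxycyclohex-2-en-1-one F4; HF·pyridine in MeCN followed by TsOH removes the silyl group and closes the ring through 11 to 12.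

Step 5. 12 carries two vinylogous-ester carbonyls, and the preference for C4 rests only on an inductive argument, so some C5 alcohol is to be expected. Conjugate hydride addition at C8a with ring opening is a further possible leak. The product alcohol ionises easily under acid. Fallback that avoids the diketone altogether, setting out from 7 and coming back at 13: 7 is opened with vinylmagnesium bromide (CH2=CHMgBr, CuI cat., THF, −30 °C) to (4S)-henicos-1-en-4-ol F5; acid-catalysed condensation with 9 (TsOH, benzene, Dean–Stark) gives 3-{[(4S)-henicos-1-en-4-yl]oxy}cyclohex-2-en-1-one F6; oxidative cleavage of the terminal alkene (OsO4 cat., NaIO4, 2,6-lutidine, dioxane/H2O) gives (3S)-3-[(3-oxocyclohex-1-en-1-yl)oxy]icosanal F7; a Lewis-acid-promoted intramolecular aldol-type addition of the vinylogous-ester α-carbon to the aldehyde (Me2AlCl, CH2Cl2, −78 °C; chair-like closure with the chain equatorial, 1,3-anti induction) gives 13 directly. This last closure is itself unproven on vinylogous esters.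

Step 2. The cross-metathesis of two unbiased terminal alkenes is statistical, Ru–H isomerisation can shift the chain length by one carbon, and the hydrogenation must not open the oxirane. Fallback without metathesis, setting out from 4 and coming back at 7: hydroboration of 4 with 9-BBN gives B-pentadecyl-9-borabicyclo[3.3.1]nonane F8, which is coupled with 4-bromobut-1-ene (Pd(OAc)2, PCy3, K3PO4·H2O, THF) to nonadec-1-ene F9; epoxidation (mCPBA, CH2Cl2) gives racemic 2-heptadecyloxirane F10; hydrolytic kinetic resolution with (S,S)-(salen)Co(OAc) (trivalent cobalt; salen = N,N'-bis(3,5-di-tert-butylsalicylidene)cyclohexane-1,2-diamine dianion) and 0.55 equiv of water leaves 7 and removes the other enantiomer as (R)-nonadecane-1,2-diol F11.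

**Further compounds**

F1 | step 4 | methyl (3S)-3-hydroxyicosanoate | CCCCCCCCCCCCCCCCC[C@H](O)CC(=O)OC
F2 | step 4 | methyl (3S)-3-[(tert-butyldimethylsilyl)oxy]icosanoate | CCCCCCCCCCCCCCCCC[C@H](O[Si](C)(C)C(C)(C)C)CC(=O)OC
F3 | step 4 | (3S)-3-[(tert-butyldimethylsilyl)oxy]icosanoic acid | CCCCCCCCCCCCCCCCC[C@H](O[Si](C)(C)C(C)(C)C)CC(=O)O
F4 | step 4 | 2-{(3S)-3-[(tert-butyldimethylsilyl)oxy]icosanoyl}-3-hydroxycyclohex-2-en-1-one | CCCCCCCCCCCCCCCCC[C@H](O[Si](C)(C)C(C)(C)C)CC(=O)C1=C(O)CCCC1=O
F5 | step 5 | (4S)-henicos-1-en-4-ol | CCCCCCCCCCCCCCCCC[C@H](O)CC=C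
F6 | step 5 | 3-{[(4S)-henicos-1-en-4-yl]oxy}cyclohex-2-en-1-one | CCCCCCCCCCCCCCCCC[C@H](OC1=CC(=O)CCC1)CC=C
F7 | step 5 | (3S)-3-[(3-oxocyclohex-1-en-1-yl)oxy]icosanal | CCCCCCCCCCCCCCCCC[C@H](OC1=CC(=O)CCC1)CC=O
F8 | step 2 | B-pentadecyl-9-borabicyclo[3.3.1]nonane | CCCCCCCCCCCCCCCB1C2CCCC1CCC2
F9 | step 2 | nonadec-1-ene | CCCCCCCCCCCCCCCCCC=C
F10 | step 2 | racemic 2-heptadecyloxirane | CCCCCCCCCCCCCCCCCC1CO1
F11 | step 2 | (R)-nonadecane-1,2-diol | CCCCCCCCCCCCCCCCC[C@@H](O)CO
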